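The data are simulated with constants of no real substance.

Percent of the solid substrate charged is the unit of every reading here, so we fold the charges into one number: E, the reagent charge over the solid substrate charge, is 1.00 for theta and 0.250 for epsilon.

| setting | ochre | amber | theta | epsilon |
|---|---|---|---|---|
| solid substrate | 0.40 M | 0.40 M | 0.40 M | 0.40 M |
| reagent | 0.075 M (fed, over 4.0 h) | 0.27 M (fed, over 4.0 h) | 0.400 M (fed, over 4.0 h) | 0.100 M (fed, over 4.0 h) |
| temperature | −45 °C | −20 °C |  |  |
| remark | run made earlier | run made earlier | at −40 °C until 4.0 h, from then on at 0 °C | at −40 °C throughout |
| time |  |  | 15 h | 15 h |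

- ochre (time / h: target / %): 2.50: 1.7; 5.00: 6.0; 8.00: 7.3; 10.0: 9.1
- amber (time / h: target / %): 0.500: 1.3; 1.33: 4.8; 2.00: 6.7; 4.00: 15.1

(readings scatter by 1 percentage point)

- given per volume of solution although it is solid: solid substrate
- at the start none of the solid substrate is in solution
- what has only dissolved of solid substrate counts as not reacted
- a reading or a percentage of target counts all its forms, free or not

- which one finishes higher in amount of target, in percent of the solid substrate charged ("neither" within 2 percentage points) (theta / epsilon / neither)
- amount of target at the end, in percent of the solid substrate charged, theta
- amount of target at the end, in percent of the solid substrate charged, epsilon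

1. If one reagent turns over one solid substrate, E is the fraction of the charge that can react, and below 1 the reagent is the limiting reagent.

2. We test whether E is enough. The ochre run, with E at 0.187, reads 9.1% at 10.0 h, a reading of 0.485 of its E, while the amber run, with E at 0.675, reads 15.1% at 4.00 h, a reading of 0.224. So E gives a ceiling, and the part of it reached as target differs from run to run.

3. Our own reckoning multiplies E by the part read in the run nearest in E, which gives 12.1% for epsilon and 22.4% for theta, so we expect theta to finish higher.

4. The forecast also names theta, but with 85% for theta, on the ground there that “reagent is plentiful, so dissolution limits”, and 19% for epsilon, both above our figures.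

5. The flasks give 20.1% for theta and 12.6% for epsilon, so theta finishes higher.

    starting material + target ⇌ idle adduct, settled at all times (K = 3.70 /M, ΔH = −56.0 kJ/mol)
    target ⇌ isomer of the product (K = 1.70, k = 0.0379 /min, Ea = 72.0 kJ/mol, ΔH = 11.0 kJ/mol)
    solid substrate ⇌ starting material, rate k3*(cs3 - [starting material]) while solid is left; crystals form when [starting material] > cs3 (solubility = 0.380 M, k = 0.152 /min)
    starting material + reagent → target, rate k4*[starting material]*[reagent]^1.5 (k = 0.0693 /M^1.5/min, Ea = 47.0 kJ/mol)
    (constants at −40 °C)

Theta at 15.0 h holds target and isomer of the product together at 98.6% of the charge, close to its E of 1.00, and by 150 h target still stands at 20.3%, so theta has come to rest. In the neighbour of theta with 0.68 M of solid substrate, the reagent stands at 0.588 equiv, and that neighbour holds 58.8% in those two forms. Epsilon has not come to rest: 8.2% of its reagent remains at 15.0 h, and by 150 h target reaches 13.5% and isomer of the product 11.4%, together 25.0% against its E of 0.250.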